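The plan cuts the C2–C3 bond of ring C. C2 bears O1 and the para-oxygenated ring B, so it can exist as a stabilised oxocarbenium carbon. C3 is the α-carbon of the C4 ketone, so it can act as an enol carbon. Both partners are stored in racemic enol acetal 7, a 2-aryl-4-methylidene-1,3-benzodioxine reached in three operations from 1 and 2. A confined chiral acid ionises 7 at C2 and the enol carbon returns to C2. This single isomerisation forms C2–C3, builds ring C, unveils the ketone and sets C2. Rubottom oxidation, hydrogenolysis and O7-selective alkylation with an unprotected chloro alcohol finish the target.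

Key step: step 4

Remark on descriptors: the target is (2R,3R) with an E alkene. A flavanone with the same spatial arrangement at C2 is (2S), because without the 3-oxygen ring B outranks C3.
Assumption: precedent does not show which face of cation 8 a given antipode of the confined acid shields. The antipode that leads to (2S)-9 is assigned by a test reaction.

Step 1
Reactants: 1 2,4,6-trihydroxybenzoic acid; 2 4-(benzyloxy)benzaldehyde
Product: 5 racemic 2-[4-(benzyloxy)phenyl]-5,7-dihydroxy-4H-1,3-benzodioxin-4-one, via tetrakis(trimethylsilyl) derivative 3 (not isolated), via 5,7-bis(trimethylsilyl) benzodioxinone 4 (not isolated)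
Conditions: HN(SiMe3)2, THF, 23 °C, evaporate; then 2, TMSOTf (10 mol %), CH2Cl2, −78 to −40 °C; then aq. citric acid, THF, 0 °C
Reagents that add atoms: none
Why: TMSOTf-catalysed silyl acetalisation, the opening move of the Petasis–Ferrier union: the silyl ester and an ortho silyl ether of 3 add in turn to the activated aldehyde with loss of hexamethyldisiloxane at low temperature, which avoids the hot protic acid that would decarboxylate 1 or let ring A attack the aldehyde, and C2 forms racemic, which is harmless because step 4 erases it.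

Step 2
Reactants: 5 racemic 2-[4-(benzyloxy)phenyl]-5,7-dihydroxy-4H-1,3-benzodioxin-4-one
Product: 6 racemic 5,7-bis(benzyloxy)-2-[4-(benzyloxy)phenyl]-4H-1,3-benzodioxin-4-one
Conditions: BnBr (2.4 equiv), K2CO3, dry DMF, 23 to 50 °C
Reagents that add atoms: benzyl bromide, BrCc1ccccc1
Why: Williamson etherification, routine for 5,7-dihydroxybenzodioxinones: dry carbonate should leave the acylal intact, and gentle warming overcomes the hydrogen bond of the 5-OH to the lactone carbonyl.

Step 3
Reactants: 6 racemic 5,7-bis(benzyloxy)-2-[4-(benzyloxy)phenyl]-4H-1,3-benzodioxin-4-one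
Product: 7 racemic 5,7-bis(benzyloxy)-2-[4-(benzyloxy)phenyl]-4-methylidene-4H-1,3-benzodioxine
Conditions: Cp2TiMe2 (2.5 equiv), toluene, 70 °C, dark; hexane, filtration through basic alumina (1 % Et3N)
Reagents that add atoms: dimethyltitanocene Cp2TiMe2, C[Ti+2]C.c1cc[cH-]c1.c1cc[cH-]c1
Why: Petasis methylenation, the standard way from 1,3-dioxan-4-ones and aromatic esters to their enol ethers: Cp2Ti=CH2 adds to the only carbonyl group in a [2+2] sense and cycloreverts to the alkene in a neutral medium free of Lewis acid, which spares the acetal and the benzyl ethers, and the acid-labile product is isolated over a basic support.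

Step 4
Reactants: 7 racemic 5,7-bis(benzyloxy)-2-[4-(benzyloxy)phenyl]-4-methylidene-4H-1,3-benzodioxine
Product: 9 (2S)-5,7-bis(benzyloxy)-2-[4-(benzyloxy)phenyl]-2,3-dihydro-4H-chromen-4-one, via oxocarbenium-enol ion pair 8 (not isolated)
Conditions: IDPi acid HN[P(=NSO2CF3)(O2C20H10Ar2)]2, O2C20H10Ar2 = 3,3′-diaryl-1,1′-binaphthalene-2,2′-diolate, Ar = 3,5-(CF3)2C6H3 (5 mol %, of the enantiomeric series that gives 2S), 5 Å molecular sieves, toluene (0.02 M, slow addition of 7), −60 to −30 °C; Et3N quench
Reagents that add atoms: none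
Why: Proposed new method: the acid protonates the enol oxygen O3 of 7, the C2–O3 bond breaks to give cation 8 (C2 stabilised by O1 and by the para-benzyloxy group of ring B) beside the free enol of the aryl ketone, the enol CH2 carbon (future C3) adds to C2, and loss of the proton from the former O3, now the C4 carbonyl oxygen, returns the catalyst, so that 7 is simply isomerised to 9. The closest known reaction types are the Petasis–Ferrier rearrangement of 4-methylidene-1,3-dioxanes to tetrahydropyran-4-ones under Me2AlCl and the chiral Brønsted acid catalysed aza-Petasis–Ferrier rearrangement and oxocarbenium additions, while a benzo-fused enol acetal and an enantioselective all-oxygen version are without precedent. Ring C closes in the 6-(enolendo)-endo-trig mode, since both the C3=C4 enol bond and the C2=O1 oxocarbenium bond end up inside the new six-membered ring. C2 is the only new stereocentre and is controlled by the catalyst alone: ionisation flattens C2, so both enantiomers of 7 give the same cation, and the chiral anion that holds it in its pocket leaves one face open to the tethered enol. The step needs site selectivity of ionisation and enantioface selectivity; the substrate secures the first, because opening at O1 can only revert, and protonation at the methylidene carbon leads through the same C2–O3 cleavage to the keto tautomer of 8, which re-enters by enolisation as long as the sieves keep water out. Low temperature, high dilution and the narrow pocket should hold back intermolecular Friedel–Crafts attack of ring A on 8 and acid-induced opening of 9 to the chalcone, the process that would erode the enantiomeric purity.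

Step 5
Reactants: 9 (2S)-5,7-bis(benzyloxy)-2-[4-(benzyloxy)phenyl]-2,3-dihydro-4H-chromen-4-one
Product: 10 (2S)-5,7-bis(benzyloxy)-2-[4-(benzyloxy)phenyl]-4-(trimethylsilyloxy)-2H-chromene
Conditions: TMSOTf (1.5 equiv), Et3N (3 equiv), CH2Cl2, 0 °C; cold aq. NaHCO3, used crude
Reagents that add atoms: trimethylsilyl trifluoromethanesulfonate, C[Si](C)(C)OS(=O)(=O)C(F)(F)F
Why: Soft enolisation with a silyl triflate and a tertiary amine: O-silylation of the electron-rich C4 carbonyl precedes removal of a C3 proton, so no free enolate arises that could expel O1 (retro-oxa-Michael opening), and C2 should keep its configuration.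

Step 6
Reactants: 10 (2S)-5,7-bis(benzyloxy)-2-[4-(benzyloxy)phenyl]-4-(trimethylsilyloxy)-2H-chromene
Product: 13 (2R,3R)-5,7-bis(benzyloxy)-2-[4-(benzyloxy)phenyl]-3-hydroxy-2,3-dihydro-4H-chromen-4-one, via silyloxy epoxide 11 (not isolated), via 3-O-trimethylsilyl ketone 12 (not isolated)
Conditions: dimethyldioxirane (1.1 equiv, acetone), CH2Cl2, −40 to 0 °C; then aq. citric acid, THF, 0 °C
Reagents that add atoms: dimethyldioxirane, CC1(C)OO1
Why: Rubottom oxidation: the oxidant should reach the electron-rich C3=C4 bond from the face opposite to the C2 aryl group, epoxide 11 opens with 1,4-silyl shift to 12 and mild acid frees the alcohol, so the C3–O bond is trans to ring B (also the more stable diequatorial isomer), and the descriptor at C2 changes from S to R only because C3 now outranks ring B.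

Step 7
Reactants: 13 (2R,3R)-5,7-bis(benzyloxy)-2-[4-(benzyloxy)phenyl]-3-hydroxy-2,3-dihydro-4H-chromen-4-one
Product: 14 (2R,3R)-3,5,7-trihydroxy-2-(4-hydroxyphenyl)-2,3-dihydro-4H-chromen-4-one (aromadendrin)
Conditions: H2 (1 atm), 10 % Pd/C, EtOAc/MeOH, 23 °C
Reagents that add atoms: none
Why: Catalytic hydrogenolysis of aryl benzyl ethers, routine for benzylated flavanonols: it is placed before the side chain arrives because the allylic ether and its alkene would not survive it, and the neutral medium leaves both stereocentres alone.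

Step 8
Reactants: 15 racemic 2-ethenyl-2-methyloxirane (isoprene monoxide)
Product: 16 (2E)-4-chloro-2-methylbut-2-en-1-ol
Conditions: TiCl4 (1.2 equiv), CH2Cl2, −85 °C; 1 M aq. HCl
Reagents that add atoms: titanium tetrachloride, Cl[Ti](Cl)(Cl)Cl
Why: Lewis acid mediated SN2′ opening of a vinyl oxirane: TiCl4 binds the ring oxygen, the tertiary allylic C–O bond loosens and chloride enters at the vinyl terminus, and the alkene should form with the bulky titanated CH2O group trans to CH2Cl, which is the E geometry of the target.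

Step 9
Reactants: 14 (2R,3R)-aromadendrin; 16 (2E)-4-chloro-2-methylbut-2-en-1-ol
Product: 17 (2R,3R)-3,5-dihydroxy-2-(4-hydroxyphenyl)-7-{[(2E)-4-hydroxy-3-methylbut-2-en-1-yl]oxy}-2,3-dihydro-4H-chromen-4-one
Conditions: K2CO3 (1.0 equiv), 16 (1.1 equiv), DMF, argon, 23 °C
Reagents that add atoms: none
Why: Williamson etherification steered by acidity: one equivalent of carbonate ionises only the 7-OH, which is para to the C4 carbonyl and the most acidic site, whereas the 5-OH is tied up in a hydrogen bond to that carbonyl, the 4′-OH is distinctly less acidic and the alcohols are not ionised, so the phenoxide should displace the primary allylic chloride by SN2 with the E alkene untouched, and inert gas and room temperature guard the base-sensitive trans ketol.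

Compound list
1 | 2,4,6-trihydroxybenzoic acid | OC(=O)c1c(O)cc(O)cc1O | starting material
2 | 4-(benzyloxy)benzaldehyde | O=Cc1ccc(OCc2ccccc2)cc1 | starting material
3 | trimethylsilyl 2,4,6-tris(trimethylsilyloxy)benzoate | C[Si](C)(C)OC(=O)c1c(O[Si](C)(C)C)cc(O[Si](C)(C)C)cc1O[Si](C)(C)C | intermediate
4 | racemic 2-[4-(benzyloxy)phenyl]-5,7-bis(trimethylsilyloxy)-4H-1,3-benzodioxin-4-one | O=C1OC(c2ccc(OCc3ccccc3)cc2)Oc2cc(O[Si](C)(C)C)cc(O[Si](C)(C)C)c12 | intermediate
5 | racemic 2-[4-(benzyloxy)phenyl]-5,7-dihydroxy-4H-1,3-benzodioxin-4-one | O=C1OC(c2ccc(OCc3ccccc3)cc2)Oc2cc(O)cc(O)c12 | intermediate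
6 | racemic 5,7-bis(benzyloxy)-2-[4-(benzyloxy)phenyl]-4H-1,3-benzodioxin-4-one | O=C1OC(c2ccc(OCc3ccccc3)cc2)Oc2cc(OCc3ccccc3)cc(OCc3ccccc3)c12 | intermediate
7 | racemic 5,7-bis(benzyloxy)-2-[4-(benzyloxy)phenyl]-4-methylidene-4H-1,3-benzodioxine | C=C1OC(c2ccc(OCc3ccccc3)cc2)Oc2cc(OCc3ccccc3)cc(OCc3ccccc3)c12 | intermediate
8 | ring-opened O-aryl oxocarbenium cation of aldehyde 2 that carries the free 1-hydroxyethenyl (enol) group ortho to O1, paired with the IDPi anion | C=C(O)c1c(OCc2ccccc2)cc(OCc2ccccc2)cc1[O+]=Cc1ccc(OCc2ccccc2)cc1 | intermediate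
9 | (2S)-5,7-bis(benzyloxy)-2-[4-(benzyloxy)phenyl]-2,3-dihydro-4H-chromen-4-one, (2S)-naringenin tribenzyl ether | C(c1ccccc1)Oc1cc(OCc2ccccc2)c2c(c1)O[C@H](c1ccc(OCc3ccccc3)cc1)CC2=O | intermediate
10 | (2S)-5,7-bis(benzyloxy)-2-[4-(benzyloxy)phenyl]-4-(trimethylsilyloxy)-2H-chromene | C(c1ccccc1)Oc1cc(OCc2ccccc2)c2c(c1)O[C@H](c1ccc(OCc3ccccc3)cc1)C=C2O[Si](C)(C)C | intermediate
11 | 3,4-epoxide of 10, oxirane oxygen on the face anti to the C2 aryl group, trimethylsilyloxy group at C4 | C(c1ccccc1)Oc1cc(OCc2ccccc2)c2c(c1)O[C@H](c1ccc(OCc3ccccc3)cc1)[C@H]1O[C@]12O[Si](C)(C)C | intermediate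
12 | (2R,3R)-5,7-bis(benzyloxy)-2-[4-(benzyloxy)phenyl]-3-(trimethylsilyloxy)-2,3-dihydro-4H-chromen-4-one | C(c1ccccc1)Oc1cc(OCc2ccccc2)c2c(c1)O[C@H](c1ccc(OCc3ccccc3)cc1)[C@@H](O[Si](C)(C)C)C2=O | intermediate
13 | (2R,3R)-5,7-bis(benzyloxy)-2-[4-(benzyloxy)phenyl]-3-hydroxy-2,3-dihydro-4H-chromen-4-one | C(c1ccccc1)Oc1cc(OCc2ccccc2)c2c(c1)O[C@H](c1ccc(OCc3ccccc3)cc1)[C@@H](O)C2=O | intermediate
14 | (2R,3R)-3,5,7-trihydroxy-2-(4-hydroxyphenyl)-2,3-dihydro-4H-chromen-4-one, aromadendrin | Oc1cc(O)c2c(c1)O[C@H](c1ccc(O)cc1)[C@@H](O)C2=O | intermediate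
15 | racemic 2-ethenyl-2-methyloxirane | C=CC1(C)CO1 | starting material
16 | (2E)-4-chloro-2-methylbut-2-en-1-ol | C/C(=C\CCl)CO | intermediate
17 | (2R,3R)-3,5-dihydroxy-2-(4-hydroxyphenyl)-7-{[(2E)-4-hydroxy-3-methylbut-2-en-1-yl]oxy}-2,3-dihydro-4H-chromen-4-one | C/C(=C\COc1cc(O)c2c(c1)O[C@H](c1ccc(O)cc1)[C@@H](O)C2=O)CO | target

Total step count: 9
Longest linear sequence: 8 (steps 1 to 7 and step 9; step 8 is a one-step side branch)

Steps most likely to fail

1. Step 4.
What may go wrong: the ion pair may close without face discrimination. It may be diverted by intermolecular arylation or by traces of water. The acid may also re-open ring C of the product and so racemise C2.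
Fallback, known chemistry only, sets out from 7 and comes back at 9:
- Dilute aqueous HCl in THF hydrolyses the enol acetal to 1-[2,4-bis(benzyloxy)-6-hydroxyphenyl]ethanone F1 and returns aldehyde 2.
- Heating F1 with N,N-dimethylformamide dimethyl acetal in toluene gives (2E)-1-[2,4-bis(benzyloxy)-6-hydroxyphenyl]-3-(dimethylamino)prop-2-en-1-one F2.
- HCl in CH2Cl2 closes F2, with loss of dimethylamine, to 5,7-bis(benzyloxy)-4H-chromen-4-one F3.
- A Hayashi–Miyaura asymmetric 1,4-addition of 4-(benzyloxy)phenylboronic acid to F3 should deliver 9. The catalyst is [Rh(OH)(cod)]2 with (6,6′-dimethoxybiphenyl-2,2′-diyl)bis[bis(3,4,5-trifluorophenyl)phosphane], in the antipode that leads to 2S, in toluene/H2O.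
- In this fallback the C2–aryl bond, not C2–C3, is formed under catalyst control.

2. Step 3.
What may go wrong: addition of the titanium carbene may be sluggish, because the carbonyl group is flanked by the 5-benzyloxy group and deactivated by three donor oxygens. The acylal may break down during the long heating. The enol acetal may hydrolyse during isolation.
Fallback, sets out from 6 and comes back at 9, with anionic homologation in place of carbene transfer:
- Excess lithium enolate of tert-butyl acetate (LDA, THF, −78 °C) opens the activated lactone in a crossed Claisen condensation. This gives tert-butyl 3-[2,4-bis(benzyloxy)-6-hydroxyphenyl]-3-oxopropanoate F4 and releases aldehyde 2.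
- Knoevenagel condensation of F4 with 2 (piperidine, AcOH, toluene, sieves) gives tert-butyl 2-[2,4-bis(benzyloxy)-6-hydroxybenzoyl]-3-[4-(benzyloxy)phenyl]prop-2-enoate F5.
- 1-[3,5-Bis(trifluoromethyl)phenyl]-3-[(8α,9S)-6′-methoxycinchonan-9-yl]thiourea, or its quinidine-derived pseudoenantiomer, whichever leads to 2S, catalyses the enantioselective oxa-Michael closure in toluene at −25 °C. The product is tert-butyl (2S)-5,7-bis(benzyloxy)-2-[4-(benzyloxy)phenyl]-4-oxo-3,4-dihydro-2H-chromene-3-carboxylate F6.
- p-TsOH·H2O at 80 °C in the same flask removes the ester by loss of isobutene and CO2 and should give 9.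

3. Step 1.
What may go wrong: the activated aldehyde may C-alkylate the very electron-rich ring A. Acid 1 may lose CO2 before silylation is complete. The acylal may cleave while the two aryl silyl ethers are hydrolysed.
Fallback, sets out from 1 and comes back at 6. The benzyl ethers are installed on a robust ketal, and the labile aryl acylal is made last, so it never meets base or protic desilylation:
- Acetone with (CF3CO)2O in CF3CO2H at 0 to 23 °C gives 5,7-dihydroxy-2,2-dimethyl-4H-1,3-benzodioxin-4-one F7.
- BnBr and K2CO3 in DMF give 5,7-bis(benzyloxy)-2,2-dimethyl-4H-1,3-benzodioxin-4-one F8.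
- Aqueous KOH in DMSO, followed by cold acidification, gives 2,4-bis(benzyloxy)-6-hydroxybenzoic acid F9.
- HN(SiMe3)2 converts F9 into trimethylsilyl 2,4-bis(benzyloxy)-6-(trimethylsilyloxy)benzoate F10.
- F10 condenses with 2 under TMSOTf (10 mol %) in CH2Cl2 at −78 °C and should give 6 directly.

Further compounds
F1 | step 4 | 1-[2,4-bis(benzyloxy)-6-hydroxyphenyl]ethanone | CC(=O)c1c(O)cc(OCc2ccccc2)cc1OCc1ccccc1
F2 | step 4 | (2E)-1-[2,4-bis(benzyloxy)-6-hydroxyphenyl]-3-(dimethylamino)prop-2-en-1-one | CN(C)/C=C/C(=O)c1c(O)cc(OCc2ccccc2)cc1OCc1ccccc1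
F3 | step 4 | 5,7-bis(benzyloxy)-4H-chromen-4-one | O=c1ccoc2cc(OCc3ccccc3)cc(OCc3ccccc3)c12
F4 | step 3 | tert-butyl 3-[2,4-bis(benzyloxy)-6-hydroxyphenyl]-3-oxopropanoate | CC(C)(C)OC(=O)CC(=O)c1c(O)cc(OCc2ccccc2)cc1OCc1ccccc1
F5 | step 3 | tert-butyl 2-[2,4-bis(benzyloxy)-6-hydroxybenzoyl]-3-[4-(benzyloxy)phenyl]prop-2-enoate | CC(C)(C)OC(=O)C(=Cc1ccc(OCc2ccccc2)cc1)C(=O)c1c(O)cc(OCc2ccccc2)cc1OCc1ccccc1
F6 | step 3 | tert-butyl (2S)-5,7-bis(benzyloxy)-2-[4-(benzyloxy)phenyl]-4-oxo-3,4-dihydro-2H-chromene-3-carboxylate (C3 epimerisable) | CC(C)(C)OC(=O)C1[C@@H](c2ccc(OCc3ccccc3)cc2)Oc2cc(OCc3ccccc3)cc(OCc3ccccc3)c2C1=O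
F7 | step 1 | 5,7-dihydroxy-2,2-dimethyl-4H-1,3-benzodioxin-4-one | CC1(C)OC(=O)c2c(O)cc(O)cc2O1
F8 | step 1 | 5,7-bis(benzyloxy)-2,2-dimethyl-4H-1,3-benzodioxin-4-one | CC1(C)OC(=O)c2c(OCc3ccccc3)cc(OCc3ccccc3)cc2O1
F9 | step 1 | 2,4-bis(benzyloxy)-6-hydroxybenzoic acid | OC(=O)c1c(O)cc(OCc2ccccc2)cc1OCc1ccccc1
F10 | step 1 | trimethylsilyl 2,4-bis(benzyloxy)-6-(trimethylsilyloxy)benzoate | C[Si](C)(C)OC(=O)c1c(O[Si](C)(C)C)cc(OCc2ccccc2)cc1OCc1ccccc1
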